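## Retrosynthetic overview
1. Endgame: the target comes from fluoride release of the C11 acid from a 2-(trimethylsilyl)ethyl (TMSE) ester. Before that come Yamaguchi acylation of 6β-OH, SeO2 oxidation of C12, and Luche reduction of C6=O in TMSE 9α-hydroxy-6-oxodrim-7-en-11-oate.
2. Ring-B tailoring: 9α-OH comes from aerobic hydroxylation of the vinylogous β-keto ester (C6=O / C7H2 / C8=C9–C11). C11 comes from Pd carbonylation of a C9 enol triflate, itself made by conjugate hydride addition and triflation of a trans-fused ene-1,4-dione. The C4 gem-dimethyl group comes from hydrogenolysis of a spirocyclopropane.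
3. Key disconnection: C1–C10 and C4–C5 are cut together. Ring A (C1–C2–C3–C4–C5–C10) comes from a catalytic enantioselective [4+2] of 2,6-dimethyl-1,4-benzoquinone with allylidenecyclopropane, followed by epimerisation at C5.
4. Enabling feature: ring B carries its two oxygenated carbons C6 and C9 para to each other, and C9 is flanked by C8 (bearing C12) and C10 (bearing the angular methyl). This is the pattern of the flat, C2v-symmetric quinone. Ring A is an unfunctionalised four-carbon bridge across the C5–C10 edge, and its one demand, quaternary C4, sits next to C5, which is α to C6=O and therefore correctable.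
5. Ring order: ring B is bought closed (the quinone), then ring A is closed in step 2 as the last ring of the skeleton. The cyclopropane is a temporary ring that arrives with the diene and is opened in step 6.

Key step: step 2

Remark (nomenclature): drimane numbering is used (ring A = C1–C5, C10; ring B = C5–C10; C11 on C9, C12 on C8, C13/C14 on C4, C15 on C10). "13,14-cyclo" denotes the spirocyclopropane at C4, and "11-nor" means that C11 is still missing.
Remark (assumption): the (R)-proline-derived catalyst is taken to expose the quinone face that leads to the 10S adduct drawn. If the sense is opposite, the mirror-image catalyst is used with no other change.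
Remark (assumption): the target is handled as the open 12-aldehyde/11-acid form drawn. Ring–chain tautomerism to a 12-hydroxy-11,12-olide is not considered.

## Route

Step 1
Reactants: 1 cyclopropyltriphenylphosphonium bromide; 2 acrolein
Product: 4 allylidenecyclopropane (prop-2-enylidenecyclopropane), via cyclopropylidene(triphenyl)phosphorane 3 (not isolated)
Conditions: KOt-Bu, THF, 50 °C; then 2, 0 °C to rt; pentane/water wash, distillation
Reagents that add atoms: none
Why: Wittig olefination, in which the non-stabilised cyclopropylidene ylide adds 1,2 to the enal carbonyl; the new alkene terminus is symmetric, so no E/Z or stereocentre issue arises.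

Step 2
Reactants: 4 allylidenecyclopropane; 5 2,6-dimethyl-1,4-benzoquinone
Product: 6 cis-adduct, (5β-H,10β-CH3)-13,14-cyclo-11-nordrima-2,7-diene-6,9-dione
Conditions: 4 (2 equiv), (R)-3,3-diphenyl-1-(o-tolyl)tetrahydropyrrolo[1,2-c][1,3,2]oxazaborole·Tf2NH (20 mol %), CH2Cl2, −78 to −40 °C; Et3N quench
Reagents that add atoms: none
Why: This is a concerted but asynchronous normal-demand [4+2] cycloaddition (catalytic enantioselective quinone Diels–Alder reaction with a proline-derived cationic oxazaborolidine); the cation binds the more basic, unhindered C6 carbonyl of 5 at the lone pair syn to C5–H and so makes C10 the most electrophilic ring carbon. Ring A is closed intermolecularly by suprafacial formation of two σ-bonds, C1–C10 (leading) and C4–C5 (lagging), across the C5=C10 edge of the pre-existing ring B, and no carbocycle of the skeleton is formed afterwards. The closest known reactions are the Lewis-acid-reversed orientation of 1-substituted dienes with this quinone, cationic-oxazaborolidine cycloadditions of methyl-substituted quinones, and Diels–Alder reactions of allylidenecyclopropane, whose tied-back ring removes the Z-methyl clash that makes 4-methylpenta-1,3-diene inert and whose methylenecyclopropane strain is released at C4. C10 (quaternary, CH3 β) is set by the catalyst, whose aryl group shields one face of the bound enone so that the enantiotopic C=C faces of C2v-symmetric 5 are distinguished; C5 follows as cis (5β-H) from suprafacial addition and is corrected in step 3. Regioselectivity is secured twice, by catalyst-induced polarisation (the nucleophilic CH2 terminus C1 goes to C10) and by sterics (fully substituted C4 avoids the methyl-bearing C10), and endo/exo selectivity is irrelevant because neither diene terminus becomes stereogenic. A second addition is held back because the ene-dione 6 is a much poorer, more hindered dienophile than 5.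

Step 3
Reactants: 6 cis-adduct
Product: 7 trans-ene-dione, (5α-H,10β-CH3)-13,14-cyclo-11-nordrima-2,7-diene-6,9-dione
Conditions: DBU (0.2 equiv), CH2Cl2, rt
Reagents that add atoms: none
Why: Base-mediated epimerisation through the C5 enolate (the classical cis-to-trans correction of angular-methyl quinone adducts) should give 5α-H, because reprotonation comes from the α face, anti to the C10 methyl and the β-methylene of the cyclopropane, and leads to the less congested trans-decalin; quaternary C10 blocks aromatisation, and C5 stays correctable until step 9.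

Step 4
Reactants: 7 trans-ene-dione
Product: 9 13,14-cyclo-11-nor-6-oxodrima-2,8-dien-9-yl triflate, via lithium C9 enolate 8 (not isolated)
Conditions: L-Selectride (1.0 equiv), THF, −78 °C; then Comins' reagent, −78 to 0 °C
Reagents that add atoms: Comins' reagent [N-(5-chloropyridin-2-yl)bis(trifluoromethanesulfonimide)], O=S(=O)(C(F)(F)F)N(c1ccc(Cl)cn1)S(=O)(=O)C(F)(F)F
Why: Conjugate reduction with enolate trapping (reductive enol triflation), in which the bulky hydride should add to unsubstituted C7 (β to C9=O) rather than to methyl-bearing C8, giving the C9(O–)=C8 enolate regiospecifically for O-sulfonylation; no stereocentre is created.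

Step 5
Reactants: 9 enol triflate
Product: 10 TMSE 6-oxo-13,14-cyclodrima-2,8-dien-11-oate
Conditions: Pd(OAc)2 (10 mol %), dppf, CO (1 atm), TMSCH2CH2OH (10 equiv), Et3N, DMF, 60 °C
Reagents that add atoms: carbon monoxide, [C-]#[O+]; 2-(trimethylsilyl)ethanol, C[Si](C)(C)CCO
Why: Pd(0)-catalysed alkoxycarbonylation of an enol triflate, as known for 2,6,6-trisubstituted cyclohexenyl triflates, installs C11 on C9; the unactivated vinylcyclopropane and the ketone are not substrates for Pd(0).

Step 6
Reactants: 10 keto ester
Product: 11 TMSE 6β-hydroxydrim-8-en-11-oate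
Conditions: H2 (4 atm), PtO2, AcOH, rt
Reagents that add atoms: none
Why: Adams-catalyst hydrogenation should first saturate the cis-disubstituted C2=C3 bond, then hydrogenolyse the least hindered CH2–CH2 bond of the 1,1-dialkylcyclopropane (the standard spirocyclopropane-to-gem-dimethyl unmasking) and knowingly reduce the C6 ketone from the open α face, while the tetrasubstituted ester-conjugated C8=C9 bond next to quaternary C10 and the TMSE ester are left; the C6 carbinol centre is erased in step 7.

Step 7
Reactants: 11 hydroxy ester
Product: 12 TMSE 6-oxodrim-8-en-11-oate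
Conditions: Dess–Martin periodinane, CH2Cl2, 0 °C to rt
Reagents that add atoms: none
Why: Dess–Martin oxidation returns the C6 ketone under non-enolising conditions so that C8=C9 stays in place; the ketone is needed because only it makes C7–H2 selectively acidic over C12–H3 for step 8.

Step 8
Reactants: 12 keto ester
Product: 14 TMSE 9α-hydroxy-6-oxodrim-7-en-11-oate, via 9α-hydroperoxide 13 (not isolated)
Conditions: O2 (1 atm), DBU (0.3 equiv), P(OEt)3, MeCN, 0 °C
Reagents that add atoms: dioxygen, O=O
Why: Aerobic hydroxylation of a vinylogous β-keto ester, in which the weak base removes only the doubly activated C7–H, O2 traps the extended enolate at C9 (γ to the ketone, α to the ester) with the alkene moving to C7=C8, and the phosphite reduces the hydroperoxide; O2 enters axially from the α face, anti to the adjacent axial C10 methyl, which sets 9α-OH/9β-CO2R.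

Step 9
Reactants: 14 hydroxy enone
Product: 15 TMSE 6β,9α-dihydroxydrim-7-en-11-oate
Conditions: NaBH4, CeCl3·7H2O, MeOH, −78 to 0 °C
Reagents that add atoms: none
Why: Luche 1,2-reduction, in which the β face of C6=O is closed by the two 1,3-diaxial methyl groups (C15 on C10 and the β-methyl on C4), so hydride should arrive from the α face and give the axial 6β-alcohol.

Step 10
Reactants: 15 diol
Product: 17 TMSE 6β,9α-dihydroxy-12-oxodrim-7-en-11-oate, via TMSE 6β,9α,12-trihydroxydrim-7-en-11-oate 16 (not isolated)
Conditions: SeO2 (2 equiv), 1,4-dioxane, 80 °C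
Reagents that add atoms: selenium dioxide, O=[Se]=O
Why: Riley allylic oxidation (ene reaction then [2,3]-shift), in which selenium binds the less substituted C7 and the only allylic hydrogens on the C8 side are those of C12 (C9 is fully substituted), so oxidation is channelled to C12 and carried on to the enal, as known for drim-7-enes.

Step 11
Reactants: 18 (2E,4E)-hexa-2,4-dienal; 19 malonic acid
Product: 21 (2E,4E,6E)-octa-2,4,6-trienoic acid, via (2E,4E)-hexa-2,4-dienylidenemalonic acid 20 (not isolated)
Conditions: pyridine, piperidine (cat.), 90 °C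
Reagents that add atoms: none
Why: Knoevenagel–Doebner condensation with decarboxylation gives the thermodynamically favoured new (E)-alkene and leaves the existing E,E-diene untouched.

Step 12
Reactants: 17 dihydroxy enal; 21 octatrienoic acid
Product: 23 TMSE 6β-[(2E,4E,6E)-octa-2,4,6-trienoyloxy]-9α-hydroxy-12-oxodrim-7-en-11-oate, via octatrienoic 2,4,6-trichlorobenzoic anhydride 22 (not isolated)
Conditions: 21, 2,4,6-Cl3C6H2COCl, Et3N, toluene, rt; then 17, DMAP (0.5 equiv), rt to 40 °C
Reagents that add atoms: none
Why: Yamaguchi esterification is chosen for the hindered axial 6β-OH; the tertiary 9α-OH next to quaternary C10 is inert to acyl transfer, and the C6 configuration is retained because only the O–H bond reacts.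

Step 13
Reactants: 23 TMSE ester
Product: 24 ustusoic acid B
Conditions: TBAF/AcOH (1:1), THF, 0 °C to rt
Reagents that add atoms: none
Why: Fluoride-induced β-elimination of the TMSE ester attacks silicon remote from the hindered C11 carbonyl, so the acid is released without touching the trienoate, the enal or any stereocentre; the buffer suppresses γ-deprotonation at C6.

## Compound list
1 | cyclopropyltriphenylphosphonium bromide | [Br-].C1CC1[P+](c1ccccc1)(c1ccccc1)c1ccccc1 | starting material
2 | acrolein | C=CC=O | starting material
3 | cyclopropylidene(triphenyl)phosphorane | C1CC1=P(c1ccccc1)(c1ccccc1)c1ccccc1 | intermediate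
4 | allylidenecyclopropane | C=CC=C1CC1 | intermediate
5 | 2,6-dimethyl-1,4-benzoquinone | CC1=CC(=O)C=C(C)C1=O | starting material
6 | cis-adduct, (4a'R,8a'S)-2',8a'-dimethyl-4a',8a'-dihydro-8'H-spiro[cyclopropane-1,5'-naphthalene]-1',4'-dione (5β-H,10β-CH3) | O=C1C=C(C)C(=O)[C@@]2(C)CC=CC3(CC3)[C@@H]12 | intermediate
7 | trans-ene-dione, (4a'S,8a'S) epimer of 6 (5α-H,10β-CH3) | O=C1C=C(C)C(=O)[C@@]2(C)CC=CC3(CC3)[C@H]12 | intermediate
8 | lithium C9 enolate of the 7,8-dihydro derivative of 7 | O=C1CC(C)=C([O-])[C@@]2(C)CC=CC3(CC3)[C@H]12.[Li+] | intermediate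
9 | (5α,10β)-13,14-cyclo-11-nor-6-oxodrima-2,8-dien-9-yl triflate | O=C1CC(C)=C(OS(=O)(=O)C(F)(F)F)[C@@]2(C)CC=CC3(CC3)[C@H]12 | intermediate
10 | TMSE (5α,10β)-6-oxo-13,14-cyclodrima-2,8-dien-11-oate | O=C1CC(C)=C(C(=O)OCC[Si](C)(C)C)[C@@]2(C)CC=CC3(CC3)[C@H]12 | intermediate
11 | TMSE 6β-hydroxydrim-8-en-11-oate | O[C@@H]1CC(C)=C(C(=O)OCC[Si](C)(C)C)[C@@]2(C)CCCC(C)(C)[C@H]12 | intermediate
12 | TMSE 6-oxodrim-8-en-11-oate | O=C1CC(C)=C(C(=O)OCC[Si](C)(C)C)[C@@]2(C)CCCC(C)(C)[C@H]12 | intermediate
13 | TMSE 9α-hydroperoxy-6-oxodrim-7-en-11-oate | O=C1C=C(C)[C@](OO)(C(=O)OCC[Si](C)(C)C)[C@@]2(C)CCCC(C)(C)[C@H]12 | intermediate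
14 | TMSE 9α-hydroxy-6-oxodrim-7-en-11-oate | O=C1C=C(C)[C@](O)(C(=O)OCC[Si](C)(C)C)[C@@]2(C)CCCC(C)(C)[C@H]12 | intermediate
15 | TMSE 6β,9α-dihydroxydrim-7-en-11-oate | O[C@@H]1C=C(C)[C@](O)(C(=O)OCC[Si](C)(C)C)[C@@]2(C)CCCC(C)(C)[C@H]12 | intermediate
16 | TMSE 6β,9α,12-trihydroxydrim-7-en-11-oate | O[C@@H]1C=C(CO)[C@](O)(C(=O)OCC[Si](C)(C)C)[C@@]2(C)CCCC(C)(C)[C@H]12 | intermediate
17 | TMSE 6β,9α-dihydroxy-12-oxodrim-7-en-11-oate | O[C@@H]1C=C(C=O)[C@](O)(C(=O)OCC[Si](C)(C)C)[C@@]2(C)CCCC(C)(C)[C@H]12 | intermediate
18 | (2E,4E)-hexa-2,4-dienal | C/C=C/C=C/C=O | starting material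
19 | malonic acid | OC(=O)CC(=O)O | starting material
20 | (2E,4E)-hexa-2,4-dienylidenemalonic acid | C/C=C/C=C/C=C(C(=O)O)C(=O)O | intermediate
21 | (2E,4E,6E)-octa-2,4,6-trienoic acid | C/C=C/C=C/C=C/C(=O)O | intermediate
22 | (2E,4E,6E)-octa-2,4,6-trienoic 2,4,6-trichlorobenzoic anhydride | C/C=C/C=C/C=C/C(=O)OC(=O)c1c(Cl)cc(Cl)cc1Cl | intermediate
23 | TMSE 6β-[(2E,4E,6E)-octa-2,4,6-trienoyloxy]-9α-hydroxy-12-oxodrim-7-en-11-oate | C/C=C/C=C/C=C/C(=O)O[C@@H]1C=C(C=O)[C@](O)(C(=O)OCC[Si](C)(C)C)[C@@]2(C)CCCC(C)(C)[C@H]12 | intermediate
24 | ustusoic acid B, 6β-[(2E,4E,6E)-octa-2,4,6-trienoyloxy]-9α-hydroxy-12-oxodrim-7-en-11-oic acid | C/C=C/C=C/C=C/C(=O)O[C@@H]1C=C(C=O)[C@](O)(C(=O)O)[C@@]2(C)CCCC(C)(C)[C@H]12 | target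

## Step count and risks
Total steps: 13. Longest linear sequence: 12 (steps 1–10, 12, 13).

**Step 2.** The strongly acidic catalyst may oligomerise or ring-open the strained diene faster than it cycloadds, or facial discrimination on the quinone may be insufficient. The fallback gives up catalytic induction and resolves instead. It sets out from 4 and 5 and comes back at 7. An achiral Lewis acid with the same orienting effect (BF3·OEt2, CH2Cl2, −78 °C) should give the racemic cycloadduct, that is 6 together with its mirror image, ent-cis-adduct F1. DBU as in step 3 then gives 7 together with ent-trans-ene-dione F2. The enantiomers are separated by preparative chromatography on a chiral stationary phase, and 7 re-enters the route.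

**Step 10.** The ene step may be sluggish at an alkene flanked by two oxygenated carbons, and may be overtaken by oxidation of the allylic 6β-OH or by dehydration. The fallback moves the C12 oxidation to the enone stage and uses vinylogous enolate chemistry. It sets out from 14 and comes back at 17. TMSOTf/Et3N should give, by γ-deprotonation at C12 and silylation of 9-OH, the bis-TMS extended dienol ether F4. A vinylogous Rubottom oxidation (mCPBA, NaHCO3, then mild acid) places oxygen at the diene terminus and gives the 12-hydroxy enone F5. Luche reduction as in step 9 gives triol 16, here isolated, whose primary allylic alcohol is oxidised selectively (MnO2 or TEMPO/PhI(OAc)2) to 17.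

**Step 4.** Hydride may attack the less hindered C6 carbonyl in 1,2 fashion, or proton transfer from the acidic C7–H2 may scramble the enolate before O-sulfonylation. The fallback replaces the free lithium enolate by an isolable enol silane. It sets out from 7 and comes back at 9. Copper-hydride-catalysed 1,4-hydrosilylation ([(Ph3P)CuH]6 cat., PhMe2SiH, toluene) should deliver hydride to C7 and give the C9 dimethylphenylsilyl enol ether F3. This is converted directly into 9 with CsF/PhNTf2 in DME.

## Further compounds
F1 | step 2 | ent-cis-adduct (mirror image of 6) | O=C1C=C(C)C(=O)[C@]2(C)CC=CC3(CC3)[C@H]12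
F2 | step 2 | ent-trans-ene-dione (mirror image of 7) | O=C1C=C(C)C(=O)[C@]2(C)CC=CC3(CC3)[C@@H]12
F3 | step 4 | C9 dimethylphenylsilyl enol ether of the 7,8-dihydro derivative of 7 | O=C1CC(C)=C(O[Si](C)(C)c3ccccc3)[C@@]2(C)CC=CC4(CC4)[C@H]12
F4 | step 10 | TMSE 6,9α-bis(trimethylsilyloxy)drima-6,8(12)-dien-11-oate | C[Si](C)(C)OC1=CC(=C)[C@](O[Si](C)(C)C)(C(=O)OCC[Si](C)(C)C)[C@@]2(C)CCCC(C)(C)[C@H]12
F5 | step 10 | TMSE 9α,12-dihydroxy-6-oxodrim-7-en-11-oate | O=C1C=C(CO)[C@](O)(C(=O)OCC[Si](C)(C)C)[C@@]2(C)CCCC(C)(C)[C@H]12
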